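**Plan**

- Atom labels (daucane numbering): C1 = quaternary ring-fusion carbon (CH3), C2, C3, C4 = isopropyl carbinol, C5 = ring-fusion CH, C6 = ester carbinol, C7=C8 (CH3 on C8), C9 = secondary carbinol, C10 = CH2.
- Retrosynthetic cuts, in order: aryl O–Si; C7=C8 (ring-closing metathesis); the C9 isopropenyl carbinol back to a prenyl group through its epoxide; ester C6–O; C4–isopropyl; C5–C6 (aldol with acrolein); C1–CH3 (conjugate addition); prenyl and allyl back to 3-ethoxycyclopent-2-enone.
- Forward: the five-membered ring is bought; three-component union (Me3Al, enone, acrolein), then C4 isopropyl, C6 vanillate, C9 isopropenyl carbinol; the seven-membered ring is closed last.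
- Enabling feature: C7=C8 is the only C=C of the seven-membered ring and is flanked by the carbinol carbons C6 and C9, whose arms sit trans on the adjacent cyclopentane carbons C5 and C1. Cutting it leaves two terminal alkenes held within reach, and the ring size allows only the Z alkene.
- Stereochemistry: C1 from ligand-controlled copper-catalysed conjugate addition; C5 and C6 from an anti-selective boron aldol on the enolate face away from the prenyl arm; C4 from addition anti to the C5 side chain; C9 from reagent-controlled Shi epoxidation, its C–O bond kept in the epoxide-to-allylic-alcohol step.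

Key step: step 11

**Route**

Step 1
Reactants: 1 3-ethoxycyclopent-2-en-1-one; 2 allylmagnesium bromide
Product: 4 3-(prop-2-en-1-yl)cyclopent-2-en-1-one, via tertiary allylic alcohol 3 (not isolated)
Conditions: allylMgBr, THF, 0 °C; then 1 M HCl, 0 °C
Reagents that add atoms: allylmagnesium bromide 2, C=CC[Mg]Br; water, O
Why: 1,2-addition to the vinylogous ester followed by acid hydrolysis with transposition of the carbonyl group (Stork–Danheiser sequence) should give the 3-substituted enone; no stereocentre is formed.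

Step 2
Reactants: 4 3-(prop-2-en-1-yl)cyclopent-2-en-1-one; 5 2-methylbut-2-ene
Product: 6 3-(3-methylbut-2-en-1-yl)cyclopent-2-en-1-one
Conditions: second-generation Grubbs catalyst RuCl2(H2IMes)(PCy3)(=CHPh) (cat.), 2-methylbut-2-ene (excess), CH2Cl2, 40 °C
Reagents that add atoms: 2-methylbut-2-ene 5, CC=C(C)C
Why: Cross-metathesis of the terminal alkene with the trisubstituted partner should exchange =CH2 for =C(CH3)2 with loss of propene, the conjugated trisubstituted enone alkene being inert; no stereocentre is formed.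

Step 3
Reactants: 6 3-(3-methylbut-2-en-1-yl)cyclopent-2-en-1-one; 7 trimethylaluminium
Product: 9 (R)-trimethyl{[3-methyl-3-(3-methylbut-2-en-1-yl)cyclopent-1-en-1-yl]oxy}silane, via dimethylaluminium enolate 8 (not isolated)
Conditions: Me3Al, CuTC (copper thiophene-2-carboxylate, cat.), biphenol-based phosphoramidite of bis(1-phenylethyl)amine (cat.; the enantiomer that directs CH3 to the Si face of C1), Et2O, −30 °C; then TMSOTf, −30 °C to rt
Reagents that add atoms: trimethylaluminium 7, C[Al](C)C; trimethylsilyl trifluoromethanesulfonate, C[Si](C)(C)OS(=O)(=O)C(F)(F)F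
Why: Copper-catalysed asymmetric conjugate addition of Me3Al to a β,β-disubstituted cyclopentenone should set the (R)-quaternary centre C1 under ligand control, and O-silylation of the aluminium enolate fixes the enolate regiochemistry toward C5.

Step 4
Reactants: 9 (R)-trimethyl{[3-methyl-3-(3-methylbut-2-en-1-yl)cyclopent-1-en-1-yl]oxy}silane; 10 acrolein
Product: 14 (2S,3R)-2-[(1S)-1-hydroxyprop-2-en-1-yl]-3-methyl-3-(3-methylbut-2-en-1-yl)cyclopentan-1-one, via lithium enolate 11 (not isolated), via dibutylboron enolate 12 (not isolated), via boron aldolate 13 (not isolated)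
Conditions: MeLi, THF, 0 °C; n-Bu2BOTf, −78 °C; acrolein, −78 °C; then pH 7 buffer, MeOH, H2O2, 0 °C
Reagents that add atoms: acrolein 10, C=CC=O
Why: Regiospecific release of the enolate from the silyl enol ether, lithium-to-boron exchange and a boron aldol addition through a Zimmerman–Traxler chair should give the anti (5S,6S) pair from the ring-locked (E)-enolate, with acrolein entering the C5 face away from the larger prenyl arm on C1 (cis to CH3).

Step 5
Reactants: 14 (2S,3R)-2-[(1S)-1-hydroxyprop-2-en-1-yl]-3-methyl-3-(3-methylbut-2-en-1-yl)cyclopentan-1-one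
Product: 15 (2S,3R)-3-methyl-3-(3-methylbut-2-en-1-yl)-2-[(1S)-1-(triethylsilyloxy)prop-2-en-1-yl]cyclopentan-1-one
Conditions: TESCl, imidazole, DMF, 0 °C to rt
Reagents that add atoms: triethylsilyl chloride, CC[Si](Cl)(CC)CC
Why: Silylation of the secondary alcohol blocks retro-aldol cleavage and alkoxide formation in the next step; no stereocentre is touched.

Step 6
Reactants: 15 (2S,3R)-3-methyl-3-(3-methylbut-2-en-1-yl)-2-[(1S)-1-(triethylsilyloxy)prop-2-en-1-yl]cyclopentan-1-one; 16 isopropylmagnesium chloride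
Product: 18 (1R,2S,3R)-2-[(1S)-1-hydroxyprop-2-en-1-yl]-3-methyl-3-(3-methylbut-2-en-1-yl)-1-(propan-2-yl)cyclopentan-1-ol, via tertiary alcohol triethylsilyl ether 17 (not isolated)
Conditions: i-PrMgCl, CeCl3, THF, −78 to −20 °C; then 1 M HCl, THF, 0 °C to rt
Reagents that add atoms: isopropylmagnesium chloride 16, CC(C)[Mg]Cl
Why: Organocerium-type 1,2-addition (CeCl3 suppresses enolisation and β-hydride reduction) from the carbonyl face anti to the bulky C5 side chain should set the (4R) tertiary carbinol with OH cis to the C6 arm, and the acid work-up cleaves the triethylsilyl ether.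

Step 7
Reactants: 19 vanillic acid
Product: 21 3-methoxy-4-[(triisopropylsilyl)oxy]benzoic acid, via bis-silylated silyl ester 20 (not isolated)
Conditions: TIPSCl, imidazole, DMF, rt; then AcOH, THF, H2O, rt
Reagents that add atoms: triisopropylsilyl chloride, CC(C)[Si](Cl)(C(C)C)C(C)C
Why: Bis-silylation followed by selective hydrolysis of the labile silyl ester should leave the phenol masked as a base-tolerant triisopropylsilyl ether; no stereocentre is involved.

Step 8
Reactants: 18 (1R,2S,3R)-2-[(1S)-1-hydroxyprop-2-en-1-yl]-3-methyl-3-(3-methylbut-2-en-1-yl)-1-(propan-2-yl)cyclopentan-1-ol; 21 3-methoxy-4-[(triisopropylsilyl)oxy]benzoic acid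
Product: 22 (1S)-1-[(1S,2R,5R)-2-hydroxy-5-methyl-5-(3-methylbut-2-en-1-yl)-2-(propan-2-yl)cyclopentyl]prop-2-en-1-yl 3-methoxy-4-[(triisopropylsilyl)oxy]benzoate
Conditions: DCC, DMAP, CH2Cl2, 0 °C to rt
Reagents that add atoms: 3-methoxy-4-[(triisopropylsilyl)oxy]benzoic acid 21, COc1cc(C(=O)O)ccc1O[Si](C(C)C)(C(C)C)C(C)C
Why: Steglich esterification should acylate the secondary allylic C6–OH with retention while the tertiary C4–OH stays free, and placing the ester now avoids a later choice between the C6 and C9 hydroxyl groups.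

Step 9
Reactants: 22 (1S)-1-[(1S,2R,5R)-2-hydroxy-5-methyl-5-(3-methylbut-2-en-1-yl)-2-(propan-2-yl)cyclopentyl]prop-2-en-1-yl 3-methoxy-4-[(triisopropylsilyl)oxy]benzoate
Product: 23 (1S)-1-[(1S,2R,5R)-5-{[(2S)-3,3-dimethyloxiran-2-yl]methyl}-2-hydroxy-5-methyl-2-(propan-2-yl)cyclopentyl]prop-2-en-1-yl 3-methoxy-4-[(triisopropylsilyl)oxy]benzoate
Conditions: L-fructose-derived Shi ketone (cat.), Oxone (2KHSO5·KHSO4·K2SO4), K2CO3, Bu4NHSO4, Na2B4O7 buffer, MeCN–dimethoxymethane–H2O, 0 °C
Reagents that add atoms: potassium peroxymonosulfate, [K+].[O-]S(=O)(=O)OO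
Why: In the Shi asymmetric epoxidation the chiral dioxirane should oxidise the electron-rich trisubstituted prenyl alkene far faster than the monosubstituted, ester-deactivated vinyl group, and the L-fructose-derived ketone should give the (9S)-epoxide under reagent control.

Step 10
Reactants: 23 (1S)-1-[(1S,2R,5R)-5-{[(2S)-3,3-dimethyloxiran-2-yl]methyl}-2-hydroxy-5-methyl-2-(propan-2-yl)cyclopentyl]prop-2-en-1-yl 3-methoxy-4-[(triisopropylsilyl)oxy]benzoate
Product: 24 (1S)-1-[(1S,2R,5R)-2-hydroxy-5-[(2S)-2-hydroxy-3-methylbut-3-en-1-yl]-5-methyl-2-(propan-2-yl)cyclopentyl]prop-2-en-1-yl 3-methoxy-4-[(triisopropylsilyl)oxy]benzoate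
Conditions: Et2Al(TMP) (from LiTMP and Et2AlCl), toluene, 0 °C; aqueous KNaC4H4O6 work-up
Reagents that add atoms: none
Why: Base-induced syn-elimination of the trisubstituted epoxide by the bulky aluminium amide (proton taken from a C8 methyl group, C8–O bond broken) should give the isopropenyl carbinol with the C9–O bond and so the (9S) configuration retained, the benzoate having no α-hydrogen and the trans C4 alkoxide being unable to reach the epoxide.

Step 11
Reactants: 24 (1S)-1-[(1S,2R,5R)-2-hydroxy-5-[(2S)-2-hydroxy-3-methylbut-3-en-1-yl]-5-methyl-2-(propan-2-yl)cyclopentyl]prop-2-en-1-yl 3-methoxy-4-[(triisopropylsilyl)oxy]benzoate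
Product: 25 (1R,3aR,5S,8S,8aS)-1,5-dihydroxy-3a,6-dimethyl-1-(propan-2-yl)-1,2,3,3a,4,5,8,8a-octahydroazulen-8-yl 3-methoxy-4-[(triisopropylsilyl)oxy]benzoate
Conditions: second-generation Hoveyda–Grubbs catalyst RuCl2(H2IMes)(=CH-C6H4-2-O-i-Pr) (cat.), 1,4-benzoquinone (cat.), toluene (high dilution), 80 °C
Reagents that add atoms: none
Why: The ruthenium alkylidene should first exchange onto the monosubstituted C6 vinyl group, then add across the isopropenyl alkene to a ruthenacyclobutane that cycloreverts to the C7=C8 alkene and ethene (Chauvin mechanism); the closest known reaction type is ring-closing metathesis of a vinyl carbinol with an isopropenyl carbinol to a trisubstituted cycloheptene. The seven-membered carbocycle is closed in the ring-closing-metathesis mode by joining two alkene termini whose arms are already trans on C5 and C1 of the cyclopentane, so the trans ring fusion is carried in and not made here. No stereocentre is formed, and the one new stereo-element, the ring alkene, can only be Z in a seven-membered ring. The step needs cyclisation to win over oligomerisation and over ruthenium hydride isomerisation of the C9 allylic alcohol: the quaternary C1 next to C10 and the trans-1,2 arrangement keep the termini close, high dilution disfavours dimers, and 1,4-benzoquinone intercepts hydride species. The hindered isopropenyl group is met only intramolecularly, after loading at the vinyl group, which is what should make the trisubstituted alkene accessible.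

Step 12
Reactants: 25 (1R,3aR,5S,8S,8aS)-1,5-dihydroxy-3a,6-dimethyl-1-(propan-2-yl)-1,2,3,3a,4,5,8,8a-octahydroazulen-8-yl 3-methoxy-4-[(triisopropylsilyl)oxy]benzoate
Product: 26 (1R,3aR,5S,8S,8aS)-1,5-dihydroxy-3a,6-dimethyl-1-(propan-2-yl)-1,2,3,3a,4,5,8,8a-octahydroazulen-8-yl 4-hydroxy-3-methoxybenzoate
Conditions: TBAF, AcOH, THF, 0 °C
Reagents that add atoms: none
Why: Fluoride should cleave the aryl silyl ether selectively, acetic acid buffering suppressing acyl migration from C6–O to C9–O; no stereocentre is touched.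

**Compound list**

1 | 3-ethoxycyclopent-2-en-1-one | CCOC1=CC(=O)CC1 | starting material
2 | allylmagnesium bromide | C=CC[Mg]Br | starting material
3 | 3-ethoxy-1-(prop-2-en-1-yl)cyclopent-2-en-1-ol (racemic; magnesium alkoxide until acid is added) | CCOC1=CC(O)(CC=C)CC1 | intermediate
4 | 3-(prop-2-en-1-yl)cyclopent-2-en-1-one | C=CCC1=CC(=O)CC1 | intermediate
5 | 2-methylbut-2-ene | CC=C(C)C | starting material
6 | 3-(3-methylbut-2-en-1-yl)cyclopent-2-en-1-one | CC(C)=CCC1=CC(=O)CC1 | intermediate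
7 | trimethylaluminium | C[Al](C)C | starting material
8 | dimethylaluminium (R)-3-methyl-3-(3-methylbut-2-en-1-yl)cyclopent-1-en-1-olate | CC(C)=CC[C@@]1(C)CCC(O[Al](C)C)=C1 | intermediate
9 | (R)-trimethyl{[3-methyl-3-(3-methylbut-2-en-1-yl)cyclopent-1-en-1-yl]oxy}silane | CC(C)=CC[C@@]1(C)CCC(O[Si](C)(C)C)=C1 | intermediate
10 | acrolein (prop-2-enal) | C=CC=O | starting material
11 | lithium (R)-3-methyl-3-(3-methylbut-2-en-1-yl)cyclopent-1-en-1-olate | CC(C)=CC[C@@]1(C)CCC(O[Li])=C1 | intermediate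
12 | dibutyl{[(R)-3-methyl-3-(3-methylbut-2-en-1-yl)cyclopent-1-en-1-yl]oxy}borane | CC(C)=CC[C@@]1(C)CCC(OB(CCCC)CCCC)=C1 | intermediate
13 | dibutylborinate (boron aldolate) of 14 at the C6 oxygen | C=C[C@H](OB(CCCC)CCCC)[C@H]1C(=O)CC[C@]1(C)CC=C(C)C | intermediate
14 | (2S,3R)-2-[(1S)-1-hydroxyprop-2-en-1-yl]-3-methyl-3-(3-methylbut-2-en-1-yl)cyclopentan-1-one | C=C[C@H](O)[C@H]1C(=O)CC[C@]1(C)CC=C(C)C | intermediate
15 | (2S,3R)-3-methyl-3-(3-methylbut-2-en-1-yl)-2-[(1S)-1-(triethylsilyloxy)prop-2-en-1-yl]cyclopentan-1-one | C=C[C@H](O[Si](CC)(CC)CC)[C@H]1C(=O)CC[C@]1(C)CC=C(C)C | intermediate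
16 | isopropylmagnesium chloride | CC(C)[Mg]Cl | starting material
17 | (1R,2S,3R)-3-methyl-3-(3-methylbut-2-en-1-yl)-1-(propan-2-yl)-2-[(1S)-1-(triethylsilyloxy)prop-2-en-1-yl]cyclopentan-1-ol | C=C[C@H](O[Si](CC)(CC)CC)[C@H]1[C@](O)(C(C)C)CC[C@]1(C)CC=C(C)C | intermediate
18 | (1R,2S,3R)-2-[(1S)-1-hydroxyprop-2-en-1-yl]-3-methyl-3-(3-methylbut-2-en-1-yl)-1-(propan-2-yl)cyclopentan-1-ol | C=C[C@H](O)[C@H]1[C@](O)(C(C)C)CC[C@]1(C)CC=C(C)C | intermediate
19 | vanillic acid (4-hydroxy-3-methoxybenzoic acid) | COc1cc(C(=O)O)ccc1O | starting material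
20 | triisopropylsilyl 3-methoxy-4-[(triisopropylsilyl)oxy]benzoate | COc1cc(C(=O)O[Si](C(C)C)(C(C)C)C(C)C)ccc1O[Si](C(C)C)(C(C)C)C(C)C | intermediate
21 | 3-methoxy-4-[(triisopropylsilyl)oxy]benzoic acid | COc1cc(C(=O)O)ccc1O[Si](C(C)C)(C(C)C)C(C)C | intermediate
22 | (1S)-1-[(1S,2R,5R)-2-hydroxy-5-methyl-5-(3-methylbut-2-en-1-yl)-2-(propan-2-yl)cyclopentyl]prop-2-en-1-yl 3-methoxy-4-[(triisopropylsilyl)oxy]benzoate | COc1cc(C(=O)O[C@@H](C=C)[C@H]2[C@](O)(C(C)C)CC[C@]2(C)CC=C(C)C)ccc1O[Si](C(C)C)(C(C)C)C(C)C | intermediate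
23 | (1S)-1-[(1S,2R,5R)-5-{[(2S)-3,3-dimethyloxiran-2-yl]methyl}-2-hydroxy-5-methyl-2-(propan-2-yl)cyclopentyl]prop-2-en-1-yl 3-methoxy-4-[(triisopropylsilyl)oxy]benzoate | COc1cc(C(=O)O[C@@H](C=C)[C@H]2[C@](O)(C(C)C)CC[C@]2(C)C[C@@H]3OC3(C)C)ccc1O[Si](C(C)C)(C(C)C)C(C)C | intermediate
24 | (1S)-1-[(1S,2R,5R)-2-hydroxy-5-[(2S)-2-hydroxy-3-methylbut-3-en-1-yl]-5-methyl-2-(propan-2-yl)cyclopentyl]prop-2-en-1-yl 3-methoxy-4-[(triisopropylsilyl)oxy]benzoate | COc1cc(C(=O)O[C@@H](C=C)[C@H]2[C@](O)(C(C)C)CC[C@]2(C)C[C@H](O)C(C)=C)ccc1O[Si](C(C)C)(C(C)C)C(C)C | intermediate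
25 | (1R,3aR,5S,8S,8aS)-1,5-dihydroxy-3a,6-dimethyl-1-(propan-2-yl)-1,2,3,3a,4,5,8,8a-octahydroazulen-8-yl 3-methoxy-4-[(triisopropylsilyl)oxy]benzoate | COc1cc(C(=O)O[C@H]2C=C(C)[C@@H](O)C[C@@]3(C)CC[C@@](O)(C(C)C)[C@H]23)ccc1O[Si](C(C)C)(C(C)C)C(C)C | intermediate
26 | (1R,3aR,5S,8S,8aS)-1,5-dihydroxy-3a,6-dimethyl-1-(propan-2-yl)-1,2,3,3a,4,5,8,8a-octahydroazulen-8-yl 4-hydroxy-3-methoxybenzoate (daucane labels 1R,4R,5S,6S,9S) | COc1cc(C(=O)O[C@H]2C=C(C)[C@@H](O)C[C@@]3(C)CC[C@@](O)(C(C)C)[C@H]23)ccc1O | target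

**Step count**

Total: 12 steps. Longest linear sequence: 11 steps (steps 1–6 and 8–12; step 7 prepares acid 21).

**Steps most likely to fail, with fallbacks**

Step 4. The aldol addition may show low anti/syn selectivity, incomplete bias for the enolate face away from the prenyl arm, or incomplete lithium-to-boron exchange. The fallback sets out from 9 and returns at 22. The lithium enolate 11 is used directly with acrolein. The isomers are separated, and the C6 epimer (2S,3R)-2-[(1R)-1-hydroxyprop-2-en-1-yl]-3-methyl-3-(3-methylbut-2-en-1-yl)cyclopentan-1-one F1 is kept and not discarded. It is silylated as in step 5 to the triethylsilyl ether F2. Treatment as in step 6 gives the tertiary alcohol silyl ether F3 and, after acid, the C6-epimeric diol F4. Mitsunobu esterification of F4 with acid 21 (PPh3, DIAD, toluene, 0 °C) then forms the C6–O bond with inversion and delivers 22. C6 is thus set by SN2 displacement and not by the aldol step.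

Step 10. The aluminium amide may attack or complex the ester, or remove a proton at C10 instead of at a C8 methyl group. The fallback sets out from 23 and returns at 26. Silyl-triflate-mediated opening (TMSOTf, DBU, toluene, 0 °C) ionises the epoxide at the tertiary C8 and eliminates toward a methyl group. This gives the C4,C9-bis(trimethylsilyl) ether of 24, F5, in which the allylic alcohol is already masked. Ring-closing metathesis of F5 under the step 11 conditions gives the bicyclic bis(trimethylsilyl) ether F6. Fluoride under the step 12 conditions then removes all three silyl groups to give 26.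

Step 11. Ring closure onto the hindered isopropenyl group may stall, or the free C9 allylic alcohol may isomerise, leading to oligomers or a ketone. The fallback sets out from 24 and returns at 25. The C9 alcohol is oxidised (MnO2, CH2Cl2, rt) to the isopropenyl ketone F7. Ring-closing metathesis at the enone level (second-generation Grubbs catalyst RuCl2(H2IMes)(PCy3)(=CHPh), toluene, 80 °C) gives the bicyclic cycloheptenone F8. Corey–Bakshi–Shibata reduction with the (R)-methyl oxazaborolidine and BH3·SMe2 should then set the (9S) carbinol under reagent control and give 25.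

**Further compounds**

F1 | step 4 | (2S,3R)-2-[(1R)-1-hydroxyprop-2-en-1-yl]-3-methyl-3-(3-methylbut-2-en-1-yl)cyclopentan-1-one | C=C[C@@H](O)[C@H]1C(=O)CC[C@]1(C)CC=C(C)C
F2 | step 4 | (2S,3R)-3-methyl-3-(3-methylbut-2-en-1-yl)-2-[(1R)-1-(triethylsilyloxy)prop-2-en-1-yl]cyclopentan-1-one | C=C[C@@H](O[Si](CC)(CC)CC)[C@H]1C(=O)CC[C@]1(C)CC=C(C)C
F3 | step 4 | (1R,2S,3R)-3-methyl-3-(3-methylbut-2-en-1-yl)-1-(propan-2-yl)-2-[(1R)-1-(triethylsilyloxy)prop-2-en-1-yl]cyclopentan-1-ol | C=C[C@@H](O[Si](CC)(CC)CC)[C@H]1[C@](O)(C(C)C)CC[C@]1(C)CC=C(C)C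
F4 | step 4 | (1R,2S,3R)-2-[(1R)-1-hydroxyprop-2-en-1-yl]-3-methyl-3-(3-methylbut-2-en-1-yl)-1-(propan-2-yl)cyclopentan-1-ol | C=C[C@@H](O)[C@H]1[C@](O)(C(C)C)CC[C@]1(C)CC=C(C)C
F5 | step 10 | C4,C9-bis(trimethylsilyl) ether of 24 | COc1cc(C(=O)O[C@@H](C=C)[C@H]2[C@](O[Si](C)(C)C)(C(C)C)CC[C@]2(C)C[C@H](O[Si](C)(C)C)C(C)=C)ccc1O[Si](C(C)C)(C(C)C)C(C)C
F6 | step 10 | C4,C9-bis(trimethylsilyl) ether of 25 | COc1cc(C(=O)O[C@H]2C=C(C)[C@@H](O[Si](C)(C)C)C[C@@]3(C)CC[C@@](O[Si](C)(C)C)(C(C)C)[C@H]23)ccc1O[Si](C(C)C)(C(C)C)C(C)C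
F7 | step 11 | (1S)-1-[(1S,2R,5R)-2-hydroxy-5-methyl-5-(3-methyl-2-oxobut-3-en-1-yl)-2-(propan-2-yl)cyclopentyl]prop-2-en-1-yl 3-methoxy-4-[(triisopropylsilyl)oxy]benzoate | COc1cc(C(=O)O[C@@H](C=C)[C@H]2[C@](O)(C(C)C)CC[C@]2(C)CC(=O)C(C)=C)ccc1O[Si](C(C)C)(C(C)C)C(C)C
F8 | step 11 | (1R,3aR,8S,8aS)-1-hydroxy-3a,6-dimethyl-5-oxo-1-(propan-2-yl)-1,2,3,3a,4,5,8,8a-octahydroazulen-8-yl 3-methoxy-4-[(triisopropylsilyl)oxy]benzoate | COc1cc(C(=O)O[C@H]2C=C(C)C(=O)C[C@@]3(C)CC[C@@](O)(C(C)C)[C@H]23)ccc1O[Si](C(C)C)(C(C)C)C(C)C
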